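6 questions stood before me: which form holds most of the starting complex at the end of south, south-east and west, and how much of it.

| setting | ash | larch | south | south-east | west |
|---|---|---|---|---|---|
| starting complex | 0.22 M | 0.22 M | 0.22 M | 0.22 M | 0.22 M |
| incoming ligand | 0.242 M | 0.242 M | 0.242 M | 0.242 M | 0.242 M |
| leaving ligand | 0.22 M | 0.22 M | 0.220 M | 0.220 M | 0.220 M |
| capture agent | 0.0077 M | 0.027 M | 0.0110 M | 0.0220 M | 0.0440 M |
| remark | run made earlier | run made earlier |  |  |  |
| time |  |  | 20 min | 20 min | 20 min |

| run | time / min | complex with two exchanged / % | starting complex / % | complex with one exchanged / % | trapped intermediate / % |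
|---|---|---|---|---|---|
| ash | 1.50 | 1.5 | 85.7 | 12.9 | 1.2 |
| ash | 3.00 | 3.2 | 76.9 | 20.4 | 0 |
| ash | 5.00 | 2.1 | 71.5 | 25.2 | 0.5 |
| ash | 6.00 | 5.3 | 71.0 | 24.6 | 1.7 |
| ash | 8.00 | 3.9 | 66.5 | 26.6 | 0 |
| ash | 10.0 | 6.4 | 65.4 | 28.3 | 0 |
| larch | 1.50 | 0 | 87.7 | 12.7 | 0 |
| larch | 3.00 | 1.5 | 77.0 | 21.1 | 0 |
| larch | 5.00 | 2.9 | 69.9 | 25.1 | 0.1 |
| larch | 6.00 | 3.3 | 68.4 | 26.4 | 1.3 |
| larch | 8.00 | 4.7 | 65.5 | 28.8 | 1.3 |
| larch | 10.0 | 6.6 | 64.8 | 26.2 | 3.6 |

(each reading ± 1 percentage point)

- reactions considered so far: starting complex + incoming ligand <-> leaving ligand + complex with one exchanged; complex with one exchanged + incoming ligand <-> leaving ligand + complex with two exchanged; complex with two exchanged + incoming ligand <-> leaving ligand + complex with three exchanged; complex with three exchanged + incoming ligand <-> leaving ligand + complex with four exchanged; incoming ligand -> decomposed reagent; complex with one exchanged + capture agent -> trapped intermediate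

1. which of these there is most of at the end, counted by the starting complex in it, south (starting complex / trapped intermediate / complex with one exchanged / complex with two exchanged)
2. which of these there is most of at the end, counted by the starting complex in it, south-east (starting complex / trapped intermediate / complex with one exchanged / complex with two exchanged)
3. which of these there is most of at the end, counted by the starting complex in it, west (starting complex / trapped intermediate / complex with one exchanged / complex with two exchanged)
4. amount of the one of these that there is most of at the end, in percent of the starting complex charged, south
5. amount of the one of these that there is most of at the end, in percent of the starting complex charged, south-east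
6. amount of the one of these that there is most of at the end, in percent of the starting complex charged, west

At the last reading the starting complex stood at 65.4 % in ash and 64.8 % in larch, though larch held more capture agent, and in larch it read more than any other form, so I committed to starting complex as the answer, at about 65.1 % in each new flask. Then I followed one molecule. Having left the starting complex it sits as complex with one exchanged, where it may go back, go on, or be caught, and the catch is listed with no way back. So I asked what the catch costs.

Over its 10.0 min, larch had an exposure of 2.17 min, as if the whole charge had sat in that form so long. I got the catch rate in larch, the share of that form caught per minute with capture agent taken at its charge, two ways. The trapped intermediate read directly gives 0.0166 min⁻¹. The part missing from the other 3 readings, which also holds any complex with three or four exchanged, gives 0.0111 min⁻¹. They part by 1.2 percentage points, less than the scatter of 1.7 points that the second way alone carries, so neither is caught cheating and I took the mean, 0.0138 min⁻¹.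

The listed catch takes capture agent in proportion to itself and to the complex with one exchanged, pseudo-first-order in capture agent, so at a given exposure the share left does not depend on its charge. For the new flasks I held the complex with one exchanged at its last larch reading beyond 10.0 min, which gives an exposure of 4.79 min by 20 min. The capture survival, the share of capture agent left at a given exposure, is then 58.3 %. That makes the trapped intermediate 2.08 % in south and 8.34 % in west, and the west figure is less than the starting complex read in larch.

The forecast named starting complex for south, starting complex for south-east and starting complex for west, at 64 %, 62.5 % and 60 %: “Trapping pulls it down slightly, but it stays the largest species in all three runs.”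

The flasks gave starting complex at 66.5 % in south, starting complex at 65.9 % in south-east and starting complex at 64.6 % in west.

    starting complex + incoming ligand ⇌ leaving ligand + complex with one exchanged (K = 1.90, k = 0.00820 M⁻¹ s⁻¹)
    complex with one exchanged + incoming ligand ⇌ leaving ligand + complex with two exchanged (K = 1.10, k = 0.00570 M⁻¹ s⁻¹)
    complex with two exchanged + incoming ligand ⇌ leaving ligand + complex with three exchanged (K = 8.10, k = 0.00170 M⁻¹ s⁻¹)
    complex with three exchanged + incoming ligand ⇌ leaving ligand + complex with four exchanged (K = 0.900, k = 0.0220 M⁻¹ s⁻¹)
    incoming ligand → decomposed reagent (k = 8.60 × 10⁻⁴ s⁻¹)
    complex with one exchanged + capture agent → trapped intermediate (k = 0.00820 M⁻¹ s⁻¹)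

Capture agent left stood at 59 % in south, 60 % in south-east and 61 % in west, against my 58.3 %. In the neighbour of south with 0.15 M of incoming ligand, scaling the exposure by the final complex with one exchanged, 18.9 % against 25.2 %, gives 66.7 % left, and that flask held 68 %. None of the flasks had come to rest: by 200 min each held more starting complex than at its end, south 92.8 % with incoming ligand down to 0.817 % of its charge, and west 82.2 % with 16.4 % of trapped intermediate.

All runs are simulated on assumed constants; scatter was added.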